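**Plan**
- Retrosynthesis: both pyranone rings are opened at C4–C4a (Friedel–Crafts acylation) and at O1–C2 (phenol addition to an arylpropiolate), which leads back to a biphenyl-2,4'-diol and two arylpropiolate units.
- Ring A of the 8-linked flavone is then cut at C8a–C8, C7–C6 and C8a–C4a into an aryl methoxyalkyne and 3-ethoxycyclobutenone. The C8–C6' biaryl bond is the former aryl–alkyne bond, set by a Negishi coupling on a phloroglucinol-derived iodide.
- Enabling feature: in ring A of the 8-linked unit the axis carbon C8 lies between C7–OMe and the phenolic C8a–O1, with C5–O meta to both oxygens. This 2-aryl-3-methoxy-5-alkoxyphenol pattern is what a 3-alkoxy vinylketene and an aryl methyl ynol ether assemble directly.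
- Forward: ring A of the 6-linked unit is bought as 3,5-bis(benzyloxy)phenol and carried to the iodide and the ynol ether; the benzannulation builds ring A of the 8-linked unit; both rings C are then closed in one twofold acylation; BCl3 frees five hydroxyls and leaves 7-OMe.
- Stereochemistry: there is no stereocentre; the tetra-ortho-substituted axis forms without control and is obtained racemic.

Key step: step 5

Assumptions: the target SMILES carries no axial descriptor, so the racemic axis is taken as the goal. Plain locants (C2–C8a) refer to the 8-linked flavone unit (unit 1), primed locants to the 6-linked unit (unit 2). Compounds 22–24 are drawn as the Z,Z isomers expected from anti addition; any E isomer is carried along, since both geometries converge in step 10.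

**Step 1**
Reactants: 1 3,5-bis(benzyloxy)phenol
Product: 2 1,3-bis(benzyloxy)-5-(triisopropylsilyloxy)benzene
Conditions: TIPSCl, imidazole, DMF, rt
Reagents that add atoms: chlorotriisopropylsilane, CC(C)[Si](Cl)(C(C)C)C(C)C
Why: Imidazole-promoted O-silylation of the only free phenol; the bulky silyl ether survives n-BuLi, is too hindered to direct lithiation to its own ortho positions or to migrate to carbon, and can later be removed without touching benzyl ethers.

**Step 2**
Reactants: 2 1,3-bis(benzyloxy)-5-(triisopropylsilyloxy)benzene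
Product: 4 1,3-bis(benzyloxy)-2-iodo-5-(triisopropylsilyloxy)benzene, via aryllithium 3 (not isolated)
Conditions: n-BuLi, THF, 0 °C; then I2, −78 °C → rt
Reagents that add atoms: iodine, II
Why: Directed ortho-metalation; the hydrogen between the two benzyloxy groups is the most acidic, doubly coordinated site and should be removed by n-BuLi at 0 °C faster than a benzylic hydrogen (the entry to Wittig rearrangement), after which iodine traps the aryllithium.

**Step 3**
Reactants: 5 trichloroethylene
Product: 7 (E)-1,2-dichloro-1-methoxyethene, via dichloroacetylene 6 (not isolated)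
Conditions: MeOH, KH, THF, 0 °C; then 5, −50 °C → rt
Reagents that add atoms: methanol, CO
Why: Methoxide-induced dehydrochlorination to dichloroacetylene and anti addition of methanol across it (the first stage of the trichloroethylene route to alkynyl ethers) should give the E dichloroenol ether.

**Step 4**
Reactants: 7 (E)-1,2-dichloro-1-methoxyethene; 4 1,3-bis(benzyloxy)-2-iodo-5-(triisopropylsilyloxy)benzene
Product: 11 1,3-bis(benzyloxy)-2-(methoxyethynyl)-5-(triisopropylsilyloxy)benzene, via 1-chloro-2-methoxyethyne 8 (not isolated), via lithium methoxyacetylide 9 (not isolated), via methoxyethynylzinc chloride 10 (not isolated)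
Conditions: 7, n-BuLi (2 equiv), THF, −78 → −40 °C; ZnCl2, → 0 °C; then 4, Pd(PPh3)4 (cat.), rt → 45 °C
Reagents that add atoms: none
Why: Two equivalents of n-BuLi effect β-elimination to the chloroalkyne and chlorine–lithium exchange, transmetalation gives the alkynylzinc chloride, and Negishi coupling under zerovalent palladium catalysis forms the aryl–alkyne bond, the slim alkynyl partner tolerating the two ortho benzyloxy groups.

**Step 5**
Reactants: 11 1,3-bis(benzyloxy)-2-(methoxyethynyl)-5-(triisopropylsilyloxy)benzene; 12 3-ethoxycyclobut-2-en-1-one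
Product: 17 2-[2,6-bis(benzyloxy)-4-(triisopropylsilyloxy)phenyl]-5-ethoxy-3-methoxyphenol, via vinylketene 13 (not isolated), via vinylcyclobutenone 14 (not isolated), via dienylketene 15 (not isolated), via cyclohexadienone 16 (not isolated)
Conditions: PhMe, 110 °C, sealed tube (12, 2 equiv, added in portions)
Reagents that add atoms: none
Why: Danheiser benzannulation: four-electron electrocyclic opening of 12 gives the ethoxy vinylketene 13, whose ketene C=C adds [2+2] to the ynol ether so that the nucleophilic aryl-bearing alkyne carbon joins the ketene carbonyl carbon (C8a–C8) and the methoxy-bearing carbon joins the ketene α-carbon (C7–C6), giving 14. Four-electron opening of 14 to the dienylketene 15 and six-electron electrocyclisation (C8a–C4a) close ring A of unit 1 as cyclohexadienone 16, which tautomerises to phenol 17; the closest known reaction type is the cyclobutenone/alkoxyalkyne benzannulation to resorcinol monoethers. The one selectivity required is the regiochemistry of the [2+2] step, secured by the strong polarisation of the alkyne by its methoxy group, which outweighs the aryl donor, so aryl ends between OH and OMe and the ethoxy group ends at C5. No stereocentre results (the sp3 carbon of 14 is lost on ring opening). The methyl ynol ether has no β-hydrogen for retro-ene loss on heating, and the linear alkyne holds the benzyloxy groups away from the reacting carbons. The four ortho substituents never pass through an aryl–aryl coupling, because the biaryl bond is the old aryl–alkyne bond.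

**Step 6**
Reactants: 17 2-[2,6-bis(benzyloxy)-4-(triisopropylsilyloxy)phenyl]-5-ethoxy-3-methoxyphenol
Product: 18 2',6'-bis(benzyloxy)-4-ethoxy-6-methoxybiphenyl-2,4'-diol
Conditions: TBAF, AcOH, THF, 0 °C
Reagents that add atoms: none
Why: Fluoride cleaves the aryl silyl ether by Si–F bond formation under acetic acid buffering, leaving benzyl, methyl and ethyl ethers untouched.

**Step 7**
Reactants: 19 1-(benzyloxy)-4-ethynylbenzene
Product: 21 methyl 3-[4-(benzyloxy)phenyl]prop-2-ynoate, via lithium arylacetylide 20 (not isolated)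
Conditions: n-BuLi, THF, −78 °C; then ClCO2Me, −78 °C → rt
Reagents that add atoms: methyl chloroformate, COC(=O)Cl
Why: Deprotonation of the terminal alkyne and C-acylation of the lithium acetylide with the chloroformate.

**Step 8**
Reactants: 18 2',6'-bis(benzyloxy)-4-ethoxy-6-methoxybiphenyl-2,4'-diol; 21 methyl 3-[4-(benzyloxy)phenyl]prop-2-ynoate
Product: 22 dimethyl (2Z,2'Z)-3,3'-{[2',6'-bis(benzyloxy)-4-ethoxy-6-methoxybiphenyl-2,4'-diyl]bis(oxy)}bis{3-[4-(benzyloxy)phenyl]prop-2-enoate}
Conditions: 21 (2.5 equiv), Cs2CO3 (0.3 equiv), DMF, 70 °C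
Reagents that add atoms: none
Why: Base-catalysed conjugate addition of both phenoxides to the ynoate (oxa-Michael, first stage of the Ruhemann flavone synthesis); anti addition places aryloxy and ester cis.

**Step 9**
Reactants: 22 the bis(aryloxycinnamate) dimethyl ester
Product: 23 (2Z,2'Z)-3,3'-{[2',6'-bis(benzyloxy)-4-ethoxy-6-methoxybiphenyl-2,4'-diyl]bis(oxy)}bis{3-[4-(benzyloxy)phenyl]prop-2-enoic acid}
Conditions: LiOH, THF/MeOH/H2O, rt; then aq. HCl to pH 3
Reagents that add atoms: lithium hydroxide, [Li+].[OH-]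
Why: Saponification of the two methyl esters; hydroxide attack at the ester carbonyl should be faster than addition–elimination at the hindered, doubly donor-substituted β-carbon.

**Step 10**
Reactants: 23 the bis(aryloxycinnamic acid)
Product: 25 8-[5,7-bis(benzyloxy)-2-(4-benzyloxyphenyl)-4-oxo-4H-chromen-6-yl]-2-(4-benzyloxyphenyl)-5-ethoxy-7-methoxy-4H-chromen-4-one, via bis(mixed anhydride) 24 (not isolated)
Conditions: TFAA, CH2Cl2, 0 °C → rt
Reagents that add atoms: none
Why: Twofold intramolecular Friedel–Crafts acylation through the mixed trifluoroacetic anhydrides; each acyl group can reach only the carbon ortho to its own aryloxy oxygen (C4a between O1 and C5–OEt in unit 1, either of two equivalent carbons in unit 2), both activated by an ortho and a para alkoxy group, and the push–pull double bond rotates at the acylium stage so that both geometries close.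

**Step 11**
Reactants: 25 the protected biflavone
Product: 26 7'-O-methylagathisflavone, 8-[5,7-dihydroxy-2-(4-hydroxyphenyl)-4-oxo-4H-chromen-6-yl]-5-hydroxy-2-(4-hydroxyphenyl)-7-methoxy-4H-chromen-4-one
Conditions: BCl3, C6HMe5, CH2Cl2, −78 → 0 °C, then rt; MeOH/H2O
Reagents that add atoms: none
Why: Lewis-acid dealkylation; BCl3 removes the four benzyl groups at low temperature with pentamethylbenzene capturing the benzyl cations, and on warming cleaves the 5-O-ethyl group held in a six-membered boron chelate with the C4 carbonyl, whereas the unchelated 7-methyl ether should remain.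

**Compound list**
1 | 3,5-bis(benzyloxy)phenol | Oc1cc(OCc2ccccc2)cc(OCc2ccccc2)c1 | starting material
2 | 1,3-bis(benzyloxy)-5-(triisopropylsilyloxy)benzene | CC(C)[Si](Oc1cc(OCc2ccccc2)cc(OCc2ccccc2)c1)(C(C)C)C(C)C | intermediate
3 | 2,6-bis(benzyloxy)-4-(triisopropylsilyloxy)phenyllithium | [Li]c1c(OCc2ccccc2)cc(O[Si](C(C)C)(C(C)C)C(C)C)cc1OCc1ccccc1 | intermediate
4 | 1,3-bis(benzyloxy)-2-iodo-5-(triisopropylsilyloxy)benzene | Ic1c(OCc2ccccc2)cc(O[Si](C(C)C)(C(C)C)C(C)C)cc1OCc1ccccc1 | intermediate
5 | trichloroethylene | ClC=C(Cl)Cl | starting material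
6 | dichloroacetylene | ClC#CCl | intermediate
7 | (E)-1,2-dichloro-1-methoxyethene | CO/C(Cl)=C\Cl | intermediate
8 | 1-chloro-2-methoxyethyne | COC#CCl | intermediate
9 | lithium methoxyacetylide | [Li]C#COC | intermediate
10 | methoxyethynylzinc chloride | COC#C[Zn]Cl | intermediate
11 | 1,3-bis(benzyloxy)-2-(methoxyethynyl)-5-(triisopropylsilyloxy)benzene | COC#Cc1c(OCc2ccccc2)cc(O[Si](C(C)C)(C(C)C)C(C)C)cc1OCc1ccccc1 | intermediate
12 | 3-ethoxycyclobut-2-en-1-one | CCOC1=CC(=O)C1 | starting material
13 | 3-ethoxybuta-1,3-dien-1-one (vinylketene) | C=C(OCC)C=C=O | intermediate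
14 | 2-[2,6-bis(benzyloxy)-4-(triisopropylsilyloxy)phenyl]-4-(1-ethoxyvinyl)-3-methoxycyclobut-2-en-1-one (racemic) | C=C(OCC)C1C(OC)=C(c2c(OCc3ccccc3)cc(O[Si](C(C)C)(C(C)C)C(C)C)cc2OCc2ccccc2)C1=O | intermediate
15 | (3E)-2-[2,6-bis(benzyloxy)-4-(triisopropylsilyloxy)phenyl]-5-ethoxy-3-methoxyhexa-1,3,5-trien-1-one (dienylketene) | C=C(OCC)/C=C(/OC)C(=C=O)c1c(OCc2ccccc2)cc(O[Si](C(C)C)(C(C)C)C(C)C)cc1OCc1ccccc1 | intermediate
16 | 2-[2,6-bis(benzyloxy)-4-(triisopropylsilyloxy)phenyl]-5-ethoxy-3-methoxycyclohexa-2,4-dien-1-one | CCOC1=CC(OC)=C(c2c(OCc3ccccc3)cc(O[Si](C(C)C)(C(C)C)C(C)C)cc2OCc2ccccc2)C(=O)C1 | intermediate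
17 | 2-[2,6-bis(benzyloxy)-4-(triisopropylsilyloxy)phenyl]-5-ethoxy-3-methoxyphenol | CCOc1cc(O)c(-c2c(OCc3ccccc3)cc(O[Si](C(C)C)(C(C)C)C(C)C)cc2OCc2ccccc2)c(OC)c1 | intermediate
18 | 2',6'-bis(benzyloxy)-4-ethoxy-6-methoxybiphenyl-2,4'-diol | CCOc1cc(O)c(-c2c(OCc3ccccc3)cc(O)cc2OCc2ccccc2)c(OC)c1 | intermediate
19 | 1-(benzyloxy)-4-ethynylbenzene | C#Cc1ccc(OCc2ccccc2)cc1 | starting material
20 | lithium [4-(benzyloxy)phenyl]acetylide | [Li]C#Cc1ccc(OCc2ccccc2)cc1 | intermediate
21 | methyl 3-[4-(benzyloxy)phenyl]prop-2-ynoate | COC(=O)C#Cc1ccc(OCc2ccccc2)cc1 | intermediate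
22 | dimethyl (2Z,2'Z)-3,3'-{[2',6'-bis(benzyloxy)-4-ethoxy-6-methoxybiphenyl-2,4'-diyl]bis(oxy)}bis{3-[4-(benzyloxy)phenyl]prop-2-enoate} | CCOc1cc(O/C(c2ccc(OCc3ccccc3)cc2)=C\C(=O)OC)c(-c2c(OCc3ccccc3)cc(O/C(c3ccc(OCc4ccccc4)cc3)=C\C(=O)OC)cc2OCc2ccccc2)c(OC)c1 | intermediate
23 | (2Z,2'Z)-3,3'-{[2',6'-bis(benzyloxy)-4-ethoxy-6-methoxybiphenyl-2,4'-diyl]bis(oxy)}bis{3-[4-(benzyloxy)phenyl]prop-2-enoic acid} | CCOc1cc(O/C(c2ccc(OCc3ccccc3)cc2)=C\C(=O)O)c(-c2c(OCc3ccccc3)cc(O/C(c3ccc(OCc4ccccc4)cc3)=C\C(=O)O)cc2OCc2ccccc2)c(OC)c1 | intermediate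
24 | bis(trifluoroacetic) mixed anhydride of 23 | CCOc1cc(O/C(c2ccc(OCc3ccccc3)cc2)=C\C(=O)OC(=O)C(F)(F)F)c(-c2c(OCc3ccccc3)cc(O/C(c3ccc(OCc4ccccc4)cc3)=C\C(=O)OC(=O)C(F)(F)F)cc2OCc2ccccc2)c(OC)c1 | intermediate
25 | 8-[5,7-bis(benzyloxy)-2-(4-benzyloxyphenyl)-4-oxo-4H-chromen-6-yl]-2-(4-benzyloxyphenyl)-5-ethoxy-7-methoxy-4H-chromen-4-one | COc1cc(OCC)c2c(=O)cc(-c3ccc(OCc4ccccc4)cc3)oc2c1-c1c(OCc2ccccc2)cc2oc(-c3ccc(OCc4ccccc4)cc3)cc(=O)c2c1OCc1ccccc1 | intermediate
26 | 7'-O-methylagathisflavone | COc1cc(O)c2c(=O)cc(-c3ccc(O)cc3)oc2c1-c1c(O)cc2oc(-c3ccc(O)cc3)cc(=O)c2c1O | target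

**Step count and risks**
Total step count: 11. Longest linear sequence: 9 steps (steps 1, 2, 4, 5, 6, 8, 9, 10, 11); steps 3 and 7 prepare the two side reagents.

Steps most likely to fail:

1. Step 5. The vinylogous ester 12 may open too slowly at temperatures the electron-rich ynol ether tolerates, the vinylketene may dimerise or acylate the phenol as it forms, and the donor aryl group could erode the regiochemistry of the [2+2] step. A Diels–Alder-type addition of the alkyne across the vinylketene would end in the same phenol and is not a concern. Fallback, setting out from 11 and returning at 17: the same vinylketene 13 is generated at room temperature by photochemical Wolff rearrangement instead of thermal cyclobutenone opening. Ethyl vinyl ether is lithiated (t-BuLi, THF) to 1-ethoxyvinyllithium F1 and acylated with N-methoxy-N-methylacetamide to 3-ethoxybut-3-en-2-one F2. Its lithium enolate (LiN(SiMe3)2) is trifluoroacetylated with 2,2,2-trifluoroethyl trifluoroacetate to 5-ethoxy-1,1,1-trifluorohex-5-ene-2,4-dione F3, which undergoes detrifluoroacetylative diazo transfer (MsN3, Et3N, MeCN/H2O) to 1-diazo-3-ethoxybut-3-en-2-one F4. Irradiation of F4 with 11 (CH2Cl2, rt, then 80 °C) should give 13 with loss of nitrogen and from there 17 by the same cascade.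

2. Step 8. The twofold conjugate addition may stall on the donor-substituted ynoate, revert, or be diverted to C-attack by the ambident phloroglucinol-type phenoxides. Fallback, setting out from 18 (with 21 as the source of the vinyl partner) and returning at 22: the O–C bond is made by copper-catalysed Ullmann-type vinylation instead of conjugate addition. Hydroiodination of 21 (NaI, AcOH, 70 °C, anti addition) gives methyl (Z)-3-[4-(benzyloxy)phenyl]-3-iodoprop-2-enoate F5, which is coupled with both phenols of 18 (CuI, N,N-dimethylglycine, Cs2CO3, dioxane, 90 °C) with retention of geometry to give 22.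

3. Step 10. Acid generated in the flask may strip benzyl groups and C-benzylate the rings, the second ring closure may lag behind the first, and the push–pull mixed anhydride may be too weak an acylating agent. Fallback, setting out from 18 and returning at 25: the C4–C4a bonds are made first and the O1–C2 bonds last. Ortho-specific Casnati–Skattebøl formylation (MgCl2, Et3N, paraformaldehyde, MeCN, reflux) gives 2',6'-bis(benzyloxy)-4-ethoxy-2,4'-dihydroxy-6-methoxybiphenyl-3,3'-dicarbaldehyde F6. Excess lithium acetylide 20 (THF, −78 °C → rt) adds to both aldehydes to give 3,3'-bis{3-[4-(benzyloxy)phenyl]-1-hydroxyprop-2-yn-1-yl}-2',6'-bis(benzyloxy)-4-ethoxy-6-methoxybiphenyl-2,4'-diol F7 as a mixture of diastereomers. MnO2 (CH2Cl2) oxidises it to 3,3'-bis{3-[4-(benzyloxy)phenyl]prop-2-ynoyl}-2',6'-bis(benzyloxy)-4-ethoxy-6-methoxybiphenyl-2,4'-diol F8, and Et2NH in EtOH at reflux closes both pyranones by 6-endo addition of the ortho phenols to the ynones, giving 25.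

**Further compounds**
F1 | step 5 | 1-ethoxyvinyllithium | [Li]C(=C)OCC
F2 | step 5 | 3-ethoxybut-3-en-2-one | C=C(OCC)C(C)=O
F3 | step 5 | 5-ethoxy-1,1,1-trifluorohex-5-ene-2,4-dione | C=C(OCC)C(=O)CC(=O)C(F)(F)F
F4 | step 5 | 1-diazo-3-ethoxybut-3-en-2-one | C=C(OCC)C(=O)C=[N+]=[N-]
F5 | step 8 | methyl (Z)-3-[4-(benzyloxy)phenyl]-3-iodoprop-2-enoate | COC(=O)/C=C(\I)c1ccc(OCc2ccccc2)cc1
F6 | step 10 | 2',6'-bis(benzyloxy)-4-ethoxy-2,4'-dihydroxy-6-methoxybiphenyl-3,3'-dicarbaldehyde | CCOc1cc(OC)c(-c2c(OCc3ccccc3)cc(O)c(C=O)c2OCc2ccccc2)c(O)c1C=O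
F7 | step 10 | 3,3'-bis{3-[4-(benzyloxy)phenyl]-1-hydroxyprop-2-yn-1-yl}-2',6'-bis(benzyloxy)-4-ethoxy-6-methoxybiphenyl-2,4'-diol (mixture of diastereomers) | CCOc1cc(OC)c(-c2c(OCc3ccccc3)cc(O)c(C(O)C#Cc3ccc(OCc4ccccc4)cc3)c2OCc2ccccc2)c(O)c1C(O)C#Cc1ccc(OCc2ccccc2)cc1
F8 | step 10 | 3,3'-bis{3-[4-(benzyloxy)phenyl]prop-2-ynoyl}-2',6'-bis(benzyloxy)-4-ethoxy-6-methoxybiphenyl-2,4'-diol | CCOc1cc(OC)c(-c2c(OCc3ccccc3)cc(O)c(C(=O)C#Cc3ccc(OCc4ccccc4)cc3)c2OCc2ccccc2)c(O)c1C(=O)C#Cc1ccc(OCc2ccccc2)cc1
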